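The oxolane ring is disconnected at O1–C5 and C2–C3. Its benzylic carbon C5 and its carbon C3, whose CH2OH can stem from a malonate, stand in a 1,3-relationship across C4, which is the polarity pattern of a donor–acceptor cyclopropane, while O1–C2(aryl) is an aryl aldehyde in disguise. In the key step AlCl3 inserts the C=O group of the aldehyde into an enantiopure aryl cyclopropane-1,1-diester: the three-membered carbocycle grows by two atoms into the oxolane, C5 is inverted, C4 is carried over and C2 is set cis to C5 in one operation. An organocatalytic cyclopropanation supplies the absolute configuration; C3 is adjusted thermodynamically afterwards.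

Key step: step 5

Remark on the target: the aryl groups are 2,5-cis and the hydroxymethyl groups 3,4-trans, so one CH2OH is cis and the other trans to its neighbouring aryl group; the route places the cis pair on the two cyclopropane-derived carbons.
Remark on numbering: in 8–11 the oxolane is numbered O1, C2 (carbon from aldehyde 1), C3 (former malonate carbon), C4, C5 (former benzylic cyclopropane carbon); in the cyclopropanes C1 is the malonate carbon, C2 bears the one-carbon substituent and C3 the aryl group.
Assumption: aldehyde 1 is taken as a purchasable building block (otherwise it is one O-benzylation away from syringaldehyde).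

Step 1
Reactants: 1 4-(benzyloxy)-3,5-dimethoxybenzaldehyde; 2 (triphenylphosphoranylidene)acetaldehyde
Product: 3 (E)-3-[4-(benzyloxy)-3,5-dimethoxyphenyl]prop-2-enal
Conditions: 2 (1.2 equiv), toluene, 90 °C
Reagents that add atoms: none
Why: Wittig olefination with the formyl-stabilised ylide should give the (E)-enal under thermodynamic control, and keeping the ylide near one equivalent limits a second homologation of the less electrophilic conjugated product.

Step 2
Reactants: 3 (E)-3-[4-(benzyloxy)-3,5-dimethoxyphenyl]prop-2-enal; 4 dimethyl 2-bromomalonate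
Product: 5 dimethyl (2S,3R)-3-[4-(benzyloxy)-3,5-dimethoxyphenyl]-2-formylcyclopropane-1,1-dicarboxylate (aryl and formyl trans)
Conditions: (R)-2-[diphenyl(trimethylsilyloxy)methyl]pyrrolidine (20 mol%), 2,6-lutidine (1.1 equiv), CH2Cl2, 0 °C to rt
Reagents that add atoms: none
Why: Organocatalytic Michael-initiated ring closure (iminium–enamine cascade), in which the (R)-diarylprolinol silyl ether forms an (E)-iminium ion with one face blocked by the CPh2OSiMe3 group, the bromomalonate carbanion adds to the open face of the β-carbon (setting C3), and the enamine then displaces bromide in a 3-exo-tet closure that places the formyl group trans to the aryl group (setting C2).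

Step 3
Reactants: 5 dimethyl (2S,3R)-3-[4-(benzyloxy)-3,5-dimethoxyphenyl]-2-formylcyclopropane-1,1-dicarboxylate
Product: 6 dimethyl (2S,3R)-3-[4-(benzyloxy)-3,5-dimethoxyphenyl]-2-(hydroxymethyl)cyclopropane-1,1-dicarboxylate
Conditions: NaBH4, MeOH–THF, −20 °C; pH 7 phosphate buffer quench
Reagents that add atoms: none
Why: Chemoselective borohydride reduction of the aldehyde beside the malonate esters, with low temperature and a neutral quench to keep the γ-hydroxy ester from closing to the bicyclic lactone; no stereocentre is touched.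

Step 4
Reactants: 6 dimethyl (2S,3R)-3-[4-(benzyloxy)-3,5-dimethoxyphenyl]-2-(hydroxymethyl)cyclopropane-1,1-dicarboxylate
Product: 7 dimethyl (2S,3R)-3-[4-(benzyloxy)-3,5-dimethoxyphenyl]-2-{[(tert-butyldiphenylsilyl)oxy]methyl}cyclopropane-1,1-dicarboxylate
Conditions: TBDPSCl, imidazole, CH2Cl2, 0 °C to rt
Reagents that add atoms: tert-butyl(chloro)diphenylsilane, CC(C)(C)[Si](Cl)(c1ccccc1)c1ccccc1
Why: Standard silylation of a primary alcohol under weakly basic conditions; the bulky silyl ether cannot act as a neighbouring group in step 5 and should survive Lewis acid, hot chloride and catalytic methoxide.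

Step 5
Reactants: 7 dimethyl (2S,3R)-3-[4-(benzyloxy)-3,5-dimethoxyphenyl]-2-{[(tert-butyldiphenylsilyl)oxy]methyl}cyclopropane-1,1-dicarboxylate; 1 4-(benzyloxy)-3,5-dimethoxybenzaldehyde
Product: 8 dimethyl (2S,4S,5S)-2,5-bis[4-(benzyloxy)-3,5-dimethoxyphenyl]-4-{[(tert-butyldiphenylsilyl)oxy]methyl}oxolane-3,3-dicarboxylate (aryl groups 2,5-cis; CH2OSi cis to the C5 aryl group)
Conditions: AlCl3 (0.2 equiv), 1 (3 equiv, excess recovered), CH2Cl2, 0 °C to rt
Reagents that add atoms: none
Why: AlCl3 chelates the geminal diester and polarises the C1–C3 bond of the cyclopropane; the carbonyl oxygen of 1 attacks the benzylic carbon C3 from the rear (SN2-like), giving an aluminium malonate enolate tethered to an (E)-oxocarbenium ion, which closes by an intramolecular aldol-type C–C bond formation. The closest known reaction type is the Lewis acid-catalysed formal [3+2] cycloaddition of donor–acceptor cyclopropanes with aldehydes, used here as a two-atom ring expansion of the cyclopropane to the oxolane. The oxolane closes in a 5-(enolexo)-endo-trig mode at the oxocarbenium carbon. C5 is set by stereospecific inversion of cyclopropane C3, C4 is carried over unchanged (so the trans-cyclopropane gives the 4,5-cis oxolane), and C2 is set by an envelope transition state with both aryl groups pseudo-equatorial, which gives the 2,5-cis product. The step needs cleavage of the benzylic C1–C3 bond and not of C1–C2, and capture by the aldehyde before free ionisation; the aryl donor secures the first, and the twisted, weakly donating 4-benzyloxy group between two methoxy groups together with an excess of the nucleophilic electron-rich aldehyde secures the second.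

Step 6
Reactants: 8 dimethyl (2S,4S,5S)-2,5-bis[4-(benzyloxy)-3,5-dimethoxyphenyl]-4-{[(tert-butyldiphenylsilyl)oxy]methyl}oxolane-3,3-dicarboxylate
Product: 10 methyl (2R,3R,4S,5S)-2,5-bis[4-(benzyloxy)-3,5-dimethoxyphenyl]-4-{[(tert-butyldiphenylsilyl)oxy]methyl}oxolane-3-carboxylate (ester trans to both neighbours), via all-cis C3-epimeric ester 9 (not isolated)
Conditions: LiCl, H2O, DMSO, 150 °C; then NaOMe (0.3 equiv), MeOH–THF, 40 °C
Reagents that add atoms: none
Why: Krapcho dealkoxycarbonylation followed by base equilibration, in which kinetic protonation of the ester enolate on the face opposite the three cis substituents should give mainly 9 and catalytic methoxide then epimerises C3 to the isomer with the ester trans to both neighbours (thermodynamic control), ring opening of the enolate by loss of the ring alkoxide being a stereoelectronically disfavoured retro-5-endo-trig process.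

Step 7
Reactants: 10 methyl (2R,3R,4S,5S)-2,5-bis[4-(benzyloxy)-3,5-dimethoxyphenyl]-4-{[(tert-butyldiphenylsilyl)oxy]methyl}oxolane-3-carboxylate
Product: 11 {(2R,3S,4S,5S)-2,5-bis[4-(benzyloxy)-3,5-dimethoxyphenyl]-4-{[(tert-butyldiphenylsilyl)oxy]methyl}oxolan-3-yl}methanol
Conditions: LiAlH4, THF, 0 °C
Reagents that add atoms: none
Why: Hydride reduction of the ester to the primary alcohol, with silyl and benzyl ethers inert and no epimerisable centre under these conditions.

Step 8
Reactants: 11 {(2R,3S,4S,5S)-2,5-bis[4-(benzyloxy)-3,5-dimethoxyphenyl]-4-{[(tert-butyldiphenylsilyl)oxy]methyl}oxolan-3-yl}methanol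
Product: 12 {(2S,3S,4S,5R)-2,5-bis[4-(benzyloxy)-3,5-dimethoxyphenyl]oxolane-3,4-diyl}dimethanol
Conditions: Bu4NF, THF, rt
Reagents that add atoms: none
Why: Fluoride-driven cleavage of the Si–O bond should free the second hydroxymethyl group without touching the benzyl ethers or the benzylic ring C–O bonds.

Step 9
Reactants: 12 {(2S,3S,4S,5R)-2,5-bis[4-(benzyloxy)-3,5-dimethoxyphenyl]oxolane-3,4-diyl}dimethanol
Product: 13 4,4'-[(2S,3S,4S,5R)-3,4-bis(hydroxymethyl)oxolane-2,5-diyl]bis(2,6-dimethoxyphenol) (target)
Conditions: H2 (1 atm), 10% Pd/C, EtOAc–MeOH, rt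
Reagents that add atoms: none
Why: Catalytic hydrogenolysis of the two aryl benzyl ethers, which under neutral conditions at atmospheric pressure should be cleaved much faster than the dialkyl benzylic C–O bonds of the oxolane, releases both phenols without touching a stereocentre.

Compound list
1 | 4-(benzyloxy)-3,5-dimethoxybenzaldehyde | COc1cc(C=O)cc(OC)c1OCc1ccccc1 | starting material
2 | (triphenylphosphoranylidene)acetaldehyde | O=CC=P(c1ccccc1)(c1ccccc1)c1ccccc1 | starting material
3 | (E)-3-[4-(benzyloxy)-3,5-dimethoxyphenyl]prop-2-enal | COc1cc(/C=C/C=O)cc(OC)c1OCc1ccccc1 | intermediate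
4 | dimethyl 2-bromomalonate | COC(=O)C(Br)C(=O)OC | starting material
5 | dimethyl (2S,3R)-3-[4-(benzyloxy)-3,5-dimethoxyphenyl]-2-formylcyclopropane-1,1-dicarboxylate | COC(=O)C1(C(=O)OC)[C@@H](C=O)[C@@H]1c1cc(OC)c(OCc2ccccc2)c(OC)c1 | intermediate
6 | dimethyl (2S,3R)-3-[4-(benzyloxy)-3,5-dimethoxyphenyl]-2-(hydroxymethyl)cyclopropane-1,1-dicarboxylate | COC(=O)C1(C(=O)OC)[C@@H](CO)[C@@H]1c1cc(OC)c(OCc2ccccc2)c(OC)c1 | intermediate
7 | dimethyl (2S,3R)-3-[4-(benzyloxy)-3,5-dimethoxyphenyl]-2-{[(tert-butyldiphenylsilyl)oxy]methyl}cyclopropane-1,1-dicarboxylate | COC(=O)C1(C(=O)OC)[C@@H](CO[Si](c2ccccc2)(c2ccccc2)C(C)(C)C)[C@@H]1c1cc(OC)c(OCc2ccccc2)c(OC)c1 | intermediate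
8 | dimethyl (2S,4S,5S)-2,5-bis[4-(benzyloxy)-3,5-dimethoxyphenyl]-4-{[(tert-butyldiphenylsilyl)oxy]methyl}oxolane-3,3-dicarboxylate | COc1cc([C@H]2O[C@@H](c3cc(OC)c(OCc4ccccc4)c(OC)c3)C(C(=O)OC)(C(=O)OC)[C@H]2CO[Si](c5ccccc5)(c6ccccc6)C(C)(C)C)cc(OC)c1OCc7ccccc7 | intermediate
9 | methyl (2R,3S,4S,5S)-2,5-bis[4-(benzyloxy)-3,5-dimethoxyphenyl]-4-{[(tert-butyldiphenylsilyl)oxy]methyl}oxolane-3-carboxylate (all-cis C3 epimer, not isolated) | COc1cc([C@H]2O[C@@H](c3cc(OC)c(OCc4ccccc4)c(OC)c3)[C@@H](C(=O)OC)[C@H]2CO[Si](c5ccccc5)(c6ccccc6)C(C)(C)C)cc(OC)c1OCc7ccccc7 | intermediate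
10 | methyl (2R,3R,4S,5S)-2,5-bis[4-(benzyloxy)-3,5-dimethoxyphenyl]-4-{[(tert-butyldiphenylsilyl)oxy]methyl}oxolane-3-carboxylate | COc1cc([C@H]2O[C@@H](c3cc(OC)c(OCc4ccccc4)c(OC)c3)[C@H](C(=O)OC)[C@H]2CO[Si](c5ccccc5)(c6ccccc6)C(C)(C)C)cc(OC)c1OCc7ccccc7 | intermediate
11 | {(2R,3S,4S,5S)-2,5-bis[4-(benzyloxy)-3,5-dimethoxyphenyl]-4-{[(tert-butyldiphenylsilyl)oxy]methyl}oxolan-3-yl}methanol | COc1cc([C@H]2O[C@@H](c3cc(OC)c(OCc4ccccc4)c(OC)c3)[C@H](CO)[C@H]2CO[Si](c5ccccc5)(c6ccccc6)C(C)(C)C)cc(OC)c1OCc7ccccc7 | intermediate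
12 | {(2S,3S,4S,5R)-2,5-bis[4-(benzyloxy)-3,5-dimethoxyphenyl]oxolane-3,4-diyl}dimethanol | COc1cc([C@H]2O[C@@H](c3cc(OC)c(OCc4ccccc4)c(OC)c3)[C@H](CO)[C@H]2CO)cc(OC)c1OCc5ccccc5 | intermediate
13 | 4,4'-[(2S,3S,4S,5R)-3,4-bis(hydroxymethyl)oxolane-2,5-diyl]bis(2,6-dimethoxyphenol) | COc1cc([C@H]2O[C@@H](c3cc(OC)c(O)c(OC)c3)[C@H](CO)[C@H]2CO)cc(OC)c1O | target

Total step count: 9. Longest linear sequence: 9 steps (1 to 13; aldehyde 1 enters a second time in step 5).

Steps most likely to fail

Step 5. The benzylic C1–C3 bond may ionise to a free benzylic cation before the aldehyde is bound, which would erode the diastereomeric purity and the 4,5-cis relationship. The Lewis acid may also re-ionise the product at C5–O and epimerise it, or attack the benzyl ethers. The fallback is another two-atom ring expansion, this time of an oxirane; it sets out from 1 and comes back at 12. Reductive McMurry coupling of 1 (TiCl4, Zn, THF, reflux) should give (E)-1,2-bis[4-(benzyloxy)-3,5-dimethoxyphenyl]ethene F1. Epoxidation with dimethyldioxirane in acetone at 0 °C should give racemic trans-2,3-bis[4-(benzyloxy)-3,5-dimethoxyphenyl]oxirane F2. Photoinduced electron transfer (9,10-dicyanoanthracene, visible light, MeCN) should cleave the C–C bond of the oxirane to the achiral exo,exo carbonyl ylide. This dipole should add suprafacially to di-(−)-menthyl fumarate to give the 2,5-cis-3,4-trans oxolane diester as two diastereomers that differ in the fumarate face used. The isomer with the required core, di-(−)-menthyl (2S,3R,4R,5R)-2,5-bis[4-(benzyloxy)-3,5-dimethoxyphenyl]oxolane-3,4-dicarboxylate F3, is separated by chromatography and reduced with LiAlH4 in THF to 12.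

Step 6. Equilibration at C3 may stay incomplete at the ester oxidation level, and under hot chloride the silyl ether may be lost, after which the all-cis isomer would lactonise and lock the wrong C3 configuration. The fallback moves the equilibration to the more acidic aldehyde; it sets out from 9 (the crude decarboxylation product, taken on without methoxide) and comes back at 11. Partial reduction with iBu2AlH in CH2Cl2 at −78 °C should give (2R,3S,4S,5S)-2,5-bis[4-(benzyloxy)-3,5-dimethoxyphenyl]-4-{[(tert-butyldiphenylsilyl)oxy]methyl}oxolane-3-carbaldehyde F4. DBU in CH2Cl2 at rt should epimerise it to the isomer with the formyl group trans to both neighbours, (2R,3R,4S,5S)-2,5-bis[4-(benzyloxy)-3,5-dimethoxyphenyl]-4-{[(tert-butyldiphenylsilyl)oxy]methyl}oxolane-3-carbaldehyde F5. NaBH4 in MeOH at 0 °C then gives 11.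

Step 3. The hydroxymethyl group may close onto the cis ester during reduction, work-up or silylation, giving the bicyclic lactone. The fallback avoids the free alcohol altogether; it sets out from 5 and comes back at 7. Hydrosilylation of the aldehyde with tert-butyldiphenylsilane and catalytic [(Ph3P)CuH]6 (a hydride of monovalent copper) in toluene at rt should deliver the silyl ether 7 directly, the copper alkoxide being silylated before it can attack the ester. This fallback makes no compound outside the list (F0).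

Further compounds
F1 | step 5 | (E)-1,2-bis[4-(benzyloxy)-3,5-dimethoxyphenyl]ethene | COc1cc(/C=C/c2cc(OC)c(OCc3ccccc3)c(OC)c2)cc(OC)c1OCc1ccccc1
F2 | step 5 | rac-(2R,3R)-2,3-bis[4-(benzyloxy)-3,5-dimethoxyphenyl]oxirane (trans, one enantiomer drawn) | COc1cc([C@H]2O[C@@H]2c2cc(OC)c(OCc3ccccc3)c(OC)c2)cc(OC)c1OCc1ccccc1
F3 | step 5 | bis[(1R,2S,5R)-2-isopropyl-5-methylcyclohexyl] (2S,3R,4R,5R)-2,5-bis[4-(benzyloxy)-3,5-dimethoxyphenyl]oxolane-3,4-dicarboxylate | COc1cc([C@H]2O[C@@H](c3cc(OC)c(OCc4ccccc4)c(OC)c3)[C@H](C(=O)O[C@@H]5C[C@H](C)CC[C@H]5C(C)C)[C@H]2C(=O)O[C@@H]6C[C@H](C)CC[C@H]6C(C)C)cc(OC)c1OCc7ccccc7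
F4 | step 6 | (2R,3S,4S,5S)-2,5-bis[4-(benzyloxy)-3,5-dimethoxyphenyl]-4-{[(tert-butyldiphenylsilyl)oxy]methyl}oxolane-3-carbaldehyde | COc1cc([C@H]2O[C@@H](c3cc(OC)c(OCc4ccccc4)c(OC)c3)[C@@H](C=O)[C@H]2CO[Si](c5ccccc5)(c6ccccc6)C(C)(C)C)cc(OC)c1OCc7ccccc7
F5 | step 6 | (2R,3R,4S,5S)-2,5-bis[4-(benzyloxy)-3,5-dimethoxyphenyl]-4-{[(tert-butyldiphenylsilyl)oxy]methyl}oxolane-3-carbaldehyde | COc1cc([C@H]2O[C@@H](c3cc(OC)c(OCc4ccccc4)c(OC)c3)[C@H](C=O)[C@H]2CO[Si](c5ccccc5)(c6ccccc6)C(C)(C)C)cc(OC)c1OCc7ccccc7
F0 | step 3 | none | none
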